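Everything rests on detaching ring A from ring C (the pyranone) at both anchors at once: the aryl–oxygen bond C8a–O1 and the aryl–acyl bond C4a–C4. In the key step a 3,5-bis(benzyloxy)benzyne inserts into the C–O bond of a 2-arylacrylic acid that already carries the complete chromene unit: the carboxylate oxygen becomes O1, the acyl carbon becomes C4, and the released phenoxide closes ring C onto the methylene carbon C2. The step exploits the ortho placement of O1 and C4 on ring A, with the C5 oxygen beside C4a steering the aryne regiochemistry. The base-labile C3 centre is set afterwards by dynamic kinetic resolution.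

Key step: step 7

Assumption: C3 of an isoflavanone epimerises readily with base, so the (R) centre is set after ring construction (step 8) and steps 9 and 10 are run without strong base; 3,5-bis(benzyloxy)phenol (9) is taken as a commercial starting material.

Step 1
Reactants: 1 2,4-dihydroxyacetophenone; 2 3-methylbut-2-enal
Product: 4 1-(5-hydroxy-2,2-dimethyl-2H-chromen-6-yl)ethan-1-one, via ortho-quinone methide 3 (not isolated)
Conditions: ethylenediammonium diacetate (10 mol%), xylene, 140 °C
Reagents that add atoms: none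
Why: Knoevenagel-type condensation at the ring carbon between the two hydroxyls gives ortho-quinone methide 3, and oxa-6π electrocyclisation through the unchelated 4-oxygen closes the pyran ring while the hydrogen-bonded 2-hydroxyl stays free, the usual regiochemical outcome for 2,4-dihydroxyaryl ketones.

Step 2
Reactants: 4 1-(5-hydroxy-2,2-dimethyl-2H-chromen-6-yl)ethan-1-one
Product: 5 1-[5-(benzyloxy)-2,2-dimethyl-2H-chromen-6-yl]ethan-1-one
Conditions: BnBr, K2CO3, DMF, 60 °C
Reagents that add atoms: benzyl bromide, BrCc1ccccc1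
Why: Williamson ether synthesis; the chelated phenol is the only nucleophilic site and warm DMF should overcome its hydrogen bond.

Step 3
Reactants: 5 1-[5-(benzyloxy)-2,2-dimethyl-2H-chromen-6-yl]ethan-1-one
Product: 6 1-[5-(benzyloxy)-2,2-dimethyl-2H-chromen-6-yl]ethenyl trifluoromethanesulfonate
Conditions: KN(SiMe3)2 (1.05 equiv), THF, −78 °C; then PhNTf2, −78 to 0 °C
Reagents that add atoms: N-phenylbis(trifluoromethanesulfonimide), O=S(=O)(N(c1ccccc1)S(=O)(=O)C(F)(F)F)C(F)(F)F
Why: Enol triflate formation: the methyl group is the only enolisable position, and O-sulfonylation of the potassium enolate should give the 1-arylvinyl triflate, with the base kept near one equivalent to avoid elimination to the alkyne.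

Step 4
Reactants: 6 1-[5-(benzyloxy)-2,2-dimethyl-2H-chromen-6-yl]ethenyl trifluoromethanesulfonate
Product: 8 2-[5-(benzyloxy)-2,2-dimethyl-2H-chromen-6-yl]prop-2-enoic acid, via mixed acetic anhydride 7 (not isolated)
Conditions: Pd(OAc)2 (5 mol%), PPh3 (10 mol%), KOAc (4 equiv), CO (1 atm), DMF, 25 to 60 °C; then H2O
Reagents that add atoms: carbon monoxide, [C-]#[O+]; potassium acetate, CC(=O)[O-].[K+]; water, O
Why: Palladium-catalysed hydroxycarbonylation of a vinyl triflate: oxidative addition to zerovalent palladium, CO insertion and capture of the acylpalladium by acetate give mixed anhydride 7, which water hydrolyses to the acid, the chromene alkene and the benzyl ether being inert.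

Step 5
Reactants: 9 3,5-bis(benzyloxy)phenol
Product: 10 3,5-bis(benzyloxy)-2-bromophenol
Conditions: N-bromosuccinimide (1.0 equiv), CH2Cl2, −78 to −20 °C
Reagents that add atoms: N-bromosuccinimide, O=C1CCC(=O)N1Br
Why: Electrophilic aromatic bromination; one equivalent at low temperature should favour the two equivalent positions ortho to the hydroxyl over the more hindered position between the two benzyloxy groups, and the isomers are separable.

Step 6
Reactants: 10 3,5-bis(benzyloxy)-2-bromophenol
Product: 13 3,5-bis(benzyloxy)-2-(trimethylsilyl)phenyl trifluoromethanesulfonate, via aryl trimethylsilyl ether 11 (not isolated), via lithium ortho-silylphenoxide 12 (not isolated)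
Conditions: HN(SiMe3)2, THF, 70 °C, then evaporation; n-BuLi, THF, −100 to −78 °C; Tf2O, −100 °C to 25 °C
Reagents that add atoms: hexamethyldisilazane, C[Si](C)(C)N[Si](C)(C)C; trifluoromethanesulfonic anhydride, O=S(=O)(OS(=O)(=O)C(F)(F)F)C(F)(F)F
Why: O-silylation, bromine–lithium exchange and 1,3 O-to-C silyl shift (retro-Brook rearrangement) place silicon ortho to the phenoxide in 12, which is trapped as the triflate, the standard entry to ortho-silylaryl triflates.

Step 7
Reactants: 8 2-[5-(benzyloxy)-2,2-dimethyl-2H-chromen-6-yl]prop-2-enoic acid; 13 3,5-bis(benzyloxy)-2-(trimethylsilyl)phenyl trifluoromethanesulfonate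
Product: 17 rac-5,7-bis(benzyloxy)-3-[5-(benzyloxy)-2,2-dimethyl-2H-chromen-6-yl]chroman-4-one, via 3,5-bis(benzyloxy)benzyne 14 (not isolated), via ortho-acyloxyaryl anion 15 (not isolated), via ortho-acyl phenoxide 16 (not isolated)
Conditions: CsF (4 equiv), 13 (1.5 equiv), THF, 125 °C (sealed tube), 24 h
Reagents that add atoms: none
Why: Fluoride unmasks aryne 14 from 13; the caesium carboxylate of 8 adds through oxygen to C1 of the aryne, the aryl anion 15 attacks the neighbouring ester carbonyl through a four-membered transition state and the acyl group moves from O to C, giving phenoxide 16 with both the C8a–O1 and the C4a–C4 bonds in place. The closest known reaction type is the fluoride-mediated insertion of arynes into the C–O bond of carboxylic acids, which with α,β-unsaturated acids continues to chroman-4-ones in the same flask. Ring C then closes by 6-endo-trig oxa-Michael addition of the phenoxide oxygen to the methylene terminus of the α-aryl enone, and the enolate is protonated at C3. C3 arises in this protonation without control, so 17 is expected as the racemate and the configuration is set in step 8. The step needs regioselectivity on the unsymmetrical aryne: the benzyloxy group at C3 of 14 distorts the triple bond and stabilises negative charge at C2 inductively, so oxygen should bond to C1 and the acyl carbon to C2, which places the ketone between O1 and the C5 benzyloxy group. It also needs acyl migration to outrun protonation of 15, which the aprotic medium and the high temperature should secure.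

Step 8
Reactants: 17 rac-5,7-bis(benzyloxy)-3-[5-(benzyloxy)-2,2-dimethyl-2H-chromen-6-yl]chroman-4-one
Product: 18 (3R,4R)-5,7-bis(benzyloxy)-3-[5-(benzyloxy)-2,2-dimethyl-2H-chromen-6-yl]chroman-4-ol
Conditions: RuCl[(R,R)-TsDPEN](p-cymene) (2 mol%), HCO2H/Et3N (1:2), EtOAc, 40 °C
Reagents that add atoms: none
Why: Noyori-type asymmetric transfer hydrogenation under dynamic kinetic resolution: triethylamine racemises C3 of 17 through the enol, the (R,R)-catalyst sets C4 as (R) in its usual sense for aryl ketones, and hydride adds anti to the 3-aryl group, so only the (3R)-ketone is reduced and the cis (3R,4R) alcohol should result.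

Step 9
Reactants: 18 (3R,4R)-5,7-bis(benzyloxy)-3-[5-(benzyloxy)-2,2-dimethyl-2H-chromen-6-yl]chroman-4-ol
Product: 19 (3R)-5,7-bis(benzyloxy)-3-[5-(benzyloxy)-2,2-dimethyl-2H-chromen-6-yl]chroman-4-one
Conditions: Dess–Martin periodinane (1.3 equiv), pyridine (3 equiv), CH2Cl2, 0 °C; Na2S2O3/pH 7 buffer work-up
Reagents that add atoms: none
Why: Dess–Martin oxidation of the benzylic alcohol under buffered, near-neutral conditions at 0 °C should return the ketone without enolisation, so the C3 configuration set in step 8 is kept.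

Step 10
Reactants: 19 (3R)-5,7-bis(benzyloxy)-3-[5-(benzyloxy)-2,2-dimethyl-2H-chromen-6-yl]chroman-4-one
Product: 20 (3R)-5,7-dihydroxy-3-(5-hydroxy-2,2-dimethyl-2H-chromen-6-yl)chroman-4-one
Conditions: BCl3 (6 equiv), pentamethylbenzene (10 equiv), CH2Cl2, −78 °C; MeOH/CHCl3 quench at −78 °C, pH 7 buffer
Reagents that add atoms: none
Why: Lewis acid debenzylation with a cation scavenger: boron trichloride cleaves the three aryl benzyl ethers at −78 °C while pentamethylbenzene captures the benzyl cations, and with no base and no warm protic acid the C3 centre and the chromene alkene should survive.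

Compound list
1 | 2,4-dihydroxyacetophenone | CC(=O)c1ccc(O)cc1O | starting material
2 | 3-methylbut-2-enal | CC(C)=CC=O | starting material
3 | 4-acetyl-3-hydroxy-2-(3-methylbut-2-en-1-ylidene)cyclohexa-3,5-dien-1-one (ortho-quinone methide, not isolated) | CC(=O)C1=C(O)C(=CC=C(C)C)C(=O)C=C1 | intermediate
4 | 1-(5-hydroxy-2,2-dimethyl-2H-chromen-6-yl)ethan-1-one | CC(=O)c1ccc2OC(C)(C)C=Cc2c1O | intermediate
5 | 1-[5-(benzyloxy)-2,2-dimethyl-2H-chromen-6-yl]ethan-1-one | CC(=O)c1ccc2OC(C)(C)C=Cc2c1OCc1ccccc1 | intermediate
6 | 1-[5-(benzyloxy)-2,2-dimethyl-2H-chromen-6-yl]ethenyl trifluoromethanesulfonate | C=C(OS(=O)(=O)C(F)(F)F)c1ccc2OC(C)(C)C=Cc2c1OCc1ccccc1 | intermediate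
7 | acetic 2-[5-(benzyloxy)-2,2-dimethyl-2H-chromen-6-yl]prop-2-enoic anhydride (not isolated) | C=C(C(=O)OC(C)=O)c1ccc2OC(C)(C)C=Cc2c1OCc1ccccc1 | intermediate
8 | 2-[5-(benzyloxy)-2,2-dimethyl-2H-chromen-6-yl]prop-2-enoic acid | C=C(C(=O)O)c1ccc2OC(C)(C)C=Cc2c1OCc1ccccc1 | intermediate
9 | 3,5-bis(benzyloxy)phenol | Oc1cc(OCc2ccccc2)cc(OCc2ccccc2)c1 | starting material
10 | 3,5-bis(benzyloxy)-2-bromophenol | Oc1cc(OCc2ccccc2)cc(OCc2ccccc2)c1Br | intermediate
11 | [3,5-bis(benzyloxy)-2-bromophenoxy]trimethylsilane (not isolated) | C[Si](C)(C)Oc1cc(OCc2ccccc2)cc(OCc2ccccc2)c1Br | intermediate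
12 | lithium 3,5-bis(benzyloxy)-2-(trimethylsilyl)phenoxide (not isolated) | [Li+].[O-]c1cc(OCc2ccccc2)cc(OCc2ccccc2)c1[Si](C)(C)C | intermediate
13 | 3,5-bis(benzyloxy)-2-(trimethylsilyl)phenyl trifluoromethanesulfonate | C[Si](C)(C)c1c(OS(=O)(=O)C(F)(F)F)cc(OCc2ccccc2)cc1OCc1ccccc1 | intermediate
14 | 3,5-bis(benzyloxy)benzyne (not isolated) | C1#CC(OCc2ccccc2)=CC(OCc2ccccc2)=C1 | intermediate
15 | caesium 2,4-bis(benzyloxy)-6-{2-[5-(benzyloxy)-2,2-dimethyl-2H-chromen-6-yl]prop-2-enoyloxy}phenide (aryl anion, not isolated) | C=C(C(=O)Oc1cc(OCc2ccccc2)cc(OCc2ccccc2)[c-]1)c1ccc2OC(C)(C)C=Cc2c1OCc1ccccc1.[Cs+] | intermediate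
16 | caesium 3,5-bis(benzyloxy)-2-{2-[5-(benzyloxy)-2,2-dimethyl-2H-chromen-6-yl]prop-2-enoyl}phenoxide (not isolated) | C=C(C(=O)c1c([O-])cc(OCc2ccccc2)cc1OCc1ccccc1)c1ccc2OC(C)(C)C=Cc2c1OCc1ccccc1.[Cs+] | intermediate
17 | rac-5,7-bis(benzyloxy)-3-[5-(benzyloxy)-2,2-dimethyl-2H-chromen-6-yl]chroman-4-one | O=C1c2c(OCc3ccccc3)cc(OCc3ccccc3)cc2OCC1c1ccc2OC(C)(C)C=Cc2c1OCc1ccccc1 | intermediate
18 | (3R,4R)-5,7-bis(benzyloxy)-3-[5-(benzyloxy)-2,2-dimethyl-2H-chromen-6-yl]chroman-4-ol (3,4-cis) | O[C@H]1c2c(OCc3ccccc3)cc(OCc3ccccc3)cc2OC[C@H]1c1ccc2OC(C)(C)C=Cc2c1OCc1ccccc1 | intermediate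
19 | (3R)-5,7-bis(benzyloxy)-3-[5-(benzyloxy)-2,2-dimethyl-2H-chromen-6-yl]chroman-4-one | O=C1c2c(OCc3ccccc3)cc(OCc3ccccc3)cc2OC[C@H]1c1ccc2OC(C)(C)C=Cc2c1OCc1ccccc1 | intermediate
20 | (3R)-5,7-dihydroxy-3-(5-hydroxy-2,2-dimethyl-2H-chromen-6-yl)chroman-4-one | CC1(C)C=Cc2c(ccc([C@@H]3COc4cc(O)cc(O)c4C3=O)c2O)O1 | target

Total step count: 10. Longest linear sequence: 8 steps (steps 1 to 4, then 7 to 10, from 2,4-dihydroxyacetophenone).

Steps most likely to fail

Step 7. The aryl anion may be protonated before the acyl group migrates, which would stop at the aryl ester. A second aryne may also arylate the phenoxide or the enolate of the product, and the acrylic acid may oligomerise at 125 °C. The fallback sets out from 8 and 10. Steglich esterification (DCC, DMAP, CH2Cl2, 0 °C) should give the aryl ester 2-bromo-3,5-bis(benzyloxy)phenyl 2-[5-(benzyloxy)-2,2-dimethyl-2H-chromen-6-yl]prop-2-enoate F1. Bromine–lithium exchange (n-BuLi, THF, −100 °C) then generates the ortho-acyloxy aryl anion regiospecifically at low temperature and without a free aryne. Anionic Fries-type O-to-C acyl shift and oxa-Michael closure on warming should give 17, where the route is rejoined.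

Step 8. Hydride transfer to the electron-rich C4 carbonyl, which is flanked by the C5 benzyloxy group, may be slow, and racemisation of C3 may not keep pace with reduction, so that the resolution is not dynamic. The fallback sets out from 17. O-acylation of the potassium enolate (KN(SiMe3)2, allyl chloroformate, THF, −78 °C) should give the allyl enol carbonate 5,7-bis(benzyloxy)-3-[5-(benzyloxy)-2,2-dimethyl-2H-chromen-6-yl]-2H-chromen-4-yl prop-2-en-1-yl carbonate F2. Palladium-catalysed decarboxylative asymmetric protonation follows (Pd2(dba)3, t-BuPHOX in the enantiomeric form that delivers the (3R) product, Meldrum's acid as proton source, dioxane, 40 °C). This should give 19 directly, so the route is rejoined at 19 and steps 8 and 9 are bypassed.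

Step 10. The C3 configuration may erode through enolisation of the boron-chelated ketone during cleavage or quench, and benzyl cations may be transferred to the electron-rich ring A. The fallback sets out from 17. Debenzylation of the racemate (BCl3, pentamethylbenzene, CH2Cl2, −78 °C), where no configuration is at stake, should give rac-5,7-dihydroxy-3-(5-hydroxy-2,2-dimethyl-2H-chromen-6-yl)chroman-4-one F3. The enantiomers are then separated by preparative chromatography on a chiral stationary phase (amylose tris(3,5-dimethylphenylcarbamate), hexane/2-propanol, neutral eluent), which comes back to the route at 20. The unwanted enantiomer can be racemised with Et3N and recycled.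

Further compounds
F1 | step 7 | 2-bromo-3,5-bis(benzyloxy)phenyl 2-[5-(benzyloxy)-2,2-dimethyl-2H-chromen-6-yl]prop-2-enoate | C=C(C(=O)Oc1cc(OCc2ccccc2)cc(OCc2ccccc2)c1Br)c1ccc2OC(C)(C)C=Cc2c1OCc1ccccc1
F2 | step 8 | 5,7-bis(benzyloxy)-3-[5-(benzyloxy)-2,2-dimethyl-2H-chromen-6-yl]-2H-chromen-4-yl prop-2-en-1-yl carbonate | C=CCOC(=O)OC1=C(COc2cc(OCc3ccccc3)cc(OCc3ccccc3)c12)c1ccc2OC(C)(C)C=Cc2c1OCc1ccccc1
F3 | step 10 | rac-5,7-dihydroxy-3-(5-hydroxy-2,2-dimethyl-2H-chromen-6-yl)chroman-4-one | CC1(C)C=Cc2c(ccc(C3COc4cc(O)cc(O)c4C3=O)c2O)O1
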